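Ring B is a cyclic 1,3,5-tricarbonyl. Its butyryl-bearing ring carbon is bonded to a carbonyl carbon that sits directly on the quaternary stereocentre, which read backwards is a β-triketone methylene acylated by a malonate-type ester.
Cuts, in order: the two phenolic MOM ethers; that ring-B bond, which opens ring B to an acyclic 2,2-disubstituted 3,5,7-triketo ester (chain numbered C1 = ester carbon to C10); C4–CH2Ar; C4–C5; C2–prenyl.
Forward: ring A is bought as 5-methoxyresorcinol, then acylated, formylated, protected and converted into a benzylic bromide. The chain grows from methyl 2-methylacetoacetate by prenylation at C2 and acylation of the acetyl methyl group with a ketal-masked 3-oxohexanoyl donor.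
The β-diketone is benzylated at C4, so no kinetic enolate has to be formed selectively beside the enolisable hexanoyl ketone. The ketal is then removed, ring B closes by Dieckmann cyclisation, and the MOM ethers fall last.
Stereochemistry: the only stereocentre (C2, R) is set by alkylating the lithiated L-valine tert-butyl ester enamine with prenyl bromide. It is quaternary and non-enolisable, so it is carried through unchanged.

Key step: step 13

Assumption: β-di- and β-tricarbonyl compounds are drawn as one tautomer (20 and 21 as the chelated C3 enol, so the epimerisable C4 carries no descriptor), and the facial sense of step 7 is taken from the lithium-chelate model stated there.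

Step 1
Reactants: 1 5-methoxyresorcinol; 2 hexanoyl chloride
Product: 3 1-(2,6-dihydroxy-4-methoxyphenyl)hexan-1-one
Conditions: AlCl3 (3.5 equiv), CH2Cl2–PhNO2, 0 °C → 40 °C; then 1 M HCl
Reagents that add atoms: none
Why: Friedel–Crafts acylation (partly by O-acylation and Fries shift) of the doubly activated arene; under equilibrating AlCl3 conditions the ketone flanked by two hydroxyls, chelated on both sides, should predominate over the 4-acyl isomer, which is removed by chromatography.

Step 2
Reactants: 3 1-(2,6-dihydroxy-4-methoxyphenyl)hexan-1-one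
Product: 5 3-hexanoyl-2,4-dihydroxy-6-methoxybenzaldehyde, via aryl iminium chloride 4 (not isolated)
Conditions: POCl3 (1.2 equiv), DMF (1.5 equiv), EtOAc, 0 °C → rt; then H2O, 40 °C
Reagents that add atoms: N,N-dimethylformamide, CN(C)C=O; water, O
Why: Vilsmeier–Haack formylation; the two free ring positions of 3 are equivalent, so only one aldehyde can form, and the first formyl group deactivates the ring towards a second attack.

Step 3
Reactants: 5 3-hexanoyl-2,4-dihydroxy-6-methoxybenzaldehyde
Product: 6 3-hexanoyl-6-methoxy-2,4-bis(methoxymethoxy)benzaldehyde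
Conditions: NaH (2.2 equiv), MOMCl (2.5 equiv), DMF, 0 °C → rt
Reagents that add atoms: chloromethyl methyl ether, COCCl
Why: Williamson-type O-alkylation with a hard electrophile; full deprotonation with NaH breaks both O–H···O=C hydrogen bonds so that both phenols react, and at oxygen.

Step 4
Reactants: 6 3-hexanoyl-6-methoxy-2,4-bis(methoxymethoxy)benzaldehyde
Product: 7 1-[3-(hydroxymethyl)-4-methoxy-2,6-bis(methoxymethoxy)phenyl]hexan-1-one
Conditions: NaBH4 (0.5 equiv), MeOH–THF, −10 → 0 °C
Reagents that add atoms: none
Why: Chemoselective borohydride reduction; the aldehyde should react far faster than the aryl ketone, which is twisted out of conjugation and shielded by two ortho substituents.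

Step 5
Reactants: 7 1-[3-(hydroxymethyl)-4-methoxy-2,6-bis(methoxymethoxy)phenyl]hexan-1-one
Product: 8 1-[3-(bromomethyl)-4-methoxy-2,6-bis(methoxymethoxy)phenyl]hexan-1-one
Conditions: CBr4, PPh3, CH2Cl2, −20 → 0 °C; short silica plug, used at once
Reagents that add atoms: tetrabromomethane, BrC(Br)(Br)Br
Why: Appel reaction, which runs under neutral conditions so that the acid-labile MOM ethers survive and the reactive benzylic bromide is not exposed to acid or heat.

Step 6
Reactants: 9 methyl 2-methylacetoacetate; 10 L-valine tert-butyl ester (free base)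
Product: 11 methyl (Z)-3-{[(2S)-1-tert-butoxy-3-methyl-1-oxobutan-2-yl]amino}-2-methylbut-2-enoate
Conditions: BF3·OEt2 (cat.), toluene, reflux, Dean–Stark
Reagents that add atoms: none
Why: Acid-catalysed enamine condensation of a β-keto ester with a primary amine under azeotropic water removal; the internal N–H···O=C hydrogen bond fixes the Z geometry.

Step 7
Reactants: 11 enamine from step 6; 12 prenyl bromide
Product: 14 methyl (2R)-2-acetyl-2,5-dimethylhex-4-enoate, via prenylated imine 13 (not isolated)
Conditions: LiN(i-Pr)2 (1.1 equiv), toluene, −78 °C; THF (2 equiv); 12, −78 → −40 °C; then 1 M HCl, Et2O, 0 °C → rt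
Reagents that add atoms: water, O
Why: Auxiliary-controlled alkylation of a chiral lithioenamine of an α-alkyl β-keto ester: lithium is held by the nitrogen and both ester carbonyls in a flat tridentate chelate, the isopropyl group sends the weakly bound THF to the opposite face, prenyl bromide replaces it and is delivered in SN2 fashion from that face to give the R quaternary carbon, and mild acid then hydrolyses imine 13 and returns the auxiliary.

Step 8
Reactants: 15 methyl 3-oxohexanoate
Product: 16 methyl 2-(2-propyl-1,3-dioxolan-2-yl)acetate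
Conditions: ethylene glycol (1.5 equiv), p-TsOH (cat.), toluene, reflux, Dean–Stark
Reagents that add atoms: ethylene glycol, OCCO
Why: Acid-catalysed ketalisation with azeotropic water removal; only the ketone carbonyl reacts.

Step 9
Reactants: 16 methyl 2-(2-propyl-1,3-dioxolan-2-yl)acetate
Product: 17 2-(2-propyl-1,3-dioxolan-2-yl)acetic acid
Conditions: LiOH (1.5 equiv), THF–H2O, rt; then 1 M HCl to pH 4, 0 °C
Reagents that add atoms: lithium hydroxide, [Li+].[OH-]
Why: Ester saponification; the ketal is inert to base and should survive the brief cold acidification.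

Step 10
Reactants: 17 2-(2-propyl-1,3-dioxolan-2-yl)acetic acid; 14 methyl (2R)-2-acetyl-2,5-dimethylhex-4-enoate
Product: 19 methyl (2R)-2-methyl-2-(3-methylbut-2-en-1-yl)-3,5-dioxo-6-(2-propyl-1,3-dioxolan-2-yl)hexanoate, via acyl imidazolide 18 (not isolated)
Conditions: 17, 1,1'-carbonyldiimidazole (1.05 equiv), THF, rt; this solution added to 14 (2.1 equiv) + LiN(i-Pr)2 (2.1 equiv), THF, −78 → −20 °C; aq NH4Cl
Reagents that add atoms: 1,1'-carbonyldiimidazole, O=C(n1ccnc1)n1ccnc1 (supplies the imidazolyl group of 18 only; none of its atoms remain in 19)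
Why: Crossed Claisen-type C-acylation of a kinetic lithium enolate with an acyl imidazolide; 14 can enolise only at the acetyl methyl group, the second equivalent of enolate deprotonates the β-diketone as it forms and is recovered as 14, and the ketal keeps the third carbonyl silent.

Step 11
Reactants: 19 β-diketone from step 10; 8 benzylic bromide from step 5
Product: 20 methyl (2R)-4-{[3-hexanoyl-6-methoxy-2,4-bis(methoxymethoxy)phenyl]methyl}-2-methyl-2-(3-methylbut-2-en-1-yl)-3,5-dioxo-6-(2-propyl-1,3-dioxolan-2-yl)hexanoate
Conditions: NaH (1.0 equiv), THF, 0 °C; 8 in THF–DMF, 0 °C → rt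
Reagents that add atoms: none
Why: C-alkylation of a β-diketone; one equivalent of NaH removes only the C4 proton and leaves the hexanoyl α-hydrogens of 8 untouched, and the chelated sodium diketonate should attack the soft benzylic bromide through carbon.

Step 12
Reactants: 20 benzylated ketal from step 11
Product: 21 methyl (2R)-4-{[3-hexanoyl-6-methoxy-2,4-bis(methoxymethoxy)phenyl]methyl}-2-methyl-2-(3-methylbut-2-en-1-yl)-3,5,7-trioxodecanoate
Conditions: PPTS (0.3 equiv), acetone–H2O 10:1, 45 °C
Reagents that add atoms: water, O
Why: Acid-catalysed ketal hydrolysis; a ketone ketal ionises to a dialkyl oxocarbenium ion much more readily than an aryl formaldehyde acetal, so under PPTS buffering the MOM ethers and the prenyl alkene should remain.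

Step 13
Reactants: 21 open-chain triketo ester from step 12
Product: 22 bis(methoxymethyl) ether of Elaphopilosin B
Conditions: KOt-Bu (3 equiv), THF, 0 → 40 °C; then 1 M HCl to pH 3, 0 °C
Reagents that add atoms: none
Why: KOt-Bu turns 21 into its bis-enolate (C4 and C6 deprotonated); C6, the carbon between the C5 ketone and the butyryl carbonyl, adds to the C1 methyl ester and methoxide leaves, which is a Dieckmann (intramolecular Claisen) cyclisation of a 3,5,7-triketo ester, the reaction type that converts open-chain polyketo esters into acylphloroglucinols and acylfilicinic acids. Ring B, the only ring formed, closes in the 6-(enolexo)-exo-trig mode, and the fold is helped by the arylmethyl group on C4 and the quaternary C2, whose mutual repulsion disfavours the metal-chelated U-shaped diketonate and favours the W-shaped one in which C6 and C1 face each other; the weakly chelating potassium ion is chosen for the same reason. No stereocentre is created, and C2 carries no hydrogen and is never part of an enolate, so its R configuration should pass into 22 intact. The step needs C- rather than O-acylation: attack by the C5 enolate oxygen would give a six-membered enol lactone, but the expelled methoxide can reopen it, whereas the C-acylated product is at once deprotonated (consuming that methoxide) to the doubly enolised triketone dianion, the thermodynamic sink. Retro-Claisen cleavage at C2–C3 is held back because the base is bulky and the C3 carbonyl is hidden in an enolate. The other closures are not competitive: C4 onto C1 would make a four-membered ring, and the aldol of C8 onto C3 would need a third, far less acidic proton to be removed.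

Step 14
Reactants: 22 bis(methoxymethyl) ether of Elaphopilosin B
Product: 23 Elaphopilosin B
Conditions: conc. HCl (cat.), MeOH, rt → 40 °C
Reagents that add atoms: none
Why: Acid-catalysed acetal exchange (MOM cleavage) with methanol as formaldehyde acceptor, under the conditions customary for prenylated acylphloroglucinols and chalcones, which should be too mild to protonate the trisubstituted alkene or to dehydrate the phenol and ring-B carbonyl to a xanthene.

Compound list
1 | 5-methoxyresorcinol | COc1cc(O)cc(O)c1 | starting material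
2 | hexanoyl chloride | CCCCCC(Cl)=O | starting material
3 | 1-(2,6-dihydroxy-4-methoxyphenyl)hexan-1-one | CCCCCC(=O)c1c(O)cc(OC)cc1O | intermediate
4 | [(3-hexanoyl-2,4-dihydroxy-6-methoxyphenyl)methylidene]dimethylammonium chloride | CCCCCC(=O)c1c(O)cc(OC)c(C=[N+](C)C)c1O.[Cl-] | intermediate
5 | 3-hexanoyl-2,4-dihydroxy-6-methoxybenzaldehyde | CCCCCC(=O)c1c(O)cc(OC)c(C=O)c1O | intermediate
6 | 3-hexanoyl-6-methoxy-2,4-bis(methoxymethoxy)benzaldehyde | CCCCCC(=O)c1c(OCOC)cc(OC)c(C=O)c1OCOC | intermediate
7 | 1-[3-(hydroxymethyl)-4-methoxy-2,6-bis(methoxymethoxy)phenyl]hexan-1-one | CCCCCC(=O)c1c(OCOC)cc(OC)c(CO)c1OCOC | intermediate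
8 | 1-[3-(bromomethyl)-4-methoxy-2,6-bis(methoxymethoxy)phenyl]hexan-1-one | CCCCCC(=O)c1c(OCOC)cc(OC)c(CBr)c1OCOC | intermediate
9 | methyl 2-methylacetoacetate (racemic) | CC(=O)C(C)C(=O)OC | starting material
10 | L-valine tert-butyl ester | CC(C)[C@H](N)C(=O)OC(C)(C)C | starting material
11 | methyl (Z)-3-{[(2S)-1-tert-butoxy-3-methyl-1-oxobutan-2-yl]amino}-2-methylbut-2-enoate | COC(=O)/C(C)=C(/C)N[C@@H](C(C)C)C(=O)OC(C)(C)C | intermediate
12 | prenyl bromide | CC(C)=CCBr | starting material
13 | methyl (2R)-2-{1-[(2S)-1-tert-butoxy-3-methyl-1-oxobutan-2-yl]iminoethyl}-2,5-dimethylhex-4-enoate | CC(=N[C@@H](C(C)C)C(=O)OC(C)(C)C)[C@@](C)(CC=C(C)C)C(=O)OC | intermediate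
14 | methyl (2R)-2-acetyl-2,5-dimethylhex-4-enoate | CC(=O)[C@@](C)(CC=C(C)C)C(=O)OC | intermediate
15 | methyl 3-oxohexanoate | CCCC(=O)CC(=O)OC | starting material
16 | methyl 2-(2-propyl-1,3-dioxolan-2-yl)acetate | CCCC1(CC(=O)OC)OCCO1 | intermediate
17 | 2-(2-propyl-1,3-dioxolan-2-yl)acetic acid | CCCC1(CC(=O)O)OCCO1 | intermediate
18 | 1-[2-(2-propyl-1,3-dioxolan-2-yl)acetyl]imidazole | CCCC1(CC(=O)n2ccnc2)OCCO1 | intermediate
19 | methyl (2R)-2-methyl-2-(3-methylbut-2-en-1-yl)-3,5-dioxo-6-(2-propyl-1,3-dioxolan-2-yl)hexanoate | CCCC1(CC(=O)CC(=O)[C@@](C)(CC=C(C)C)C(=O)OC)OCCO1 | intermediate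
20 | methyl (2R)-4-{[3-hexanoyl-6-methoxy-2,4-bis(methoxymethoxy)phenyl]methyl}-2-methyl-2-(3-methylbut-2-en-1-yl)-3,5-dioxo-6-(2-propyl-1,3-dioxolan-2-yl)hexanoate (C3 enol drawn) | CCCCCC(=O)c1c(OCOC)cc(OC)c(C/C(C(=O)CC2(CCC)OCCO2)=C(/O)[C@@](C)(CC=C(C)C)C(=O)OC)c1OCOC | intermediate
21 | methyl (2R)-4-{[3-hexanoyl-6-methoxy-2,4-bis(methoxymethoxy)phenyl]methyl}-2-methyl-2-(3-methylbut-2-en-1-yl)-3,5,7-trioxodecanoate (C3 enol drawn) | CCCCCC(=O)c1c(OCOC)cc(OC)c(C/C(C(=O)CC(=O)CCC)=C(/O)[C@@](C)(CC=C(C)C)C(=O)OC)c1OCOC | intermediate
22 | (4R)-2-butanoyl-6-{[3-hexanoyl-6-methoxy-2,4-bis(methoxymethoxy)phenyl]methyl}-3,5-dihydroxy-4-methyl-4-(3-methylbut-2-en-1-yl)cyclohexa-2,5-dien-1-one | CCCCCC(=O)c1c(OCOC)cc(OC)c(CC2=C(O)[C@@](C)(CC=C(C)C)C(O)=C(C(=O)CCC)C2=O)c1OCOC | intermediate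
23 | Elaphopilosin B | CCCCCC(=O)c1c(O)cc(OC)c(CC2=C(O)[C@@](C)(CC=C(C)C)C(O)=C(C(=O)CCC)C2=O)c1O | target

Total step count: 14. Longest linear sequence: 9 steps (steps 1–5 and 11–14).

Steps most likely to fail

Step 13. The charge-delocalised bis-enolate may attack the neopentyl-type ester too slowly. Reversible O-acylation, or on heating retro-Claisen fragmentation of the chain, could then take over. The fallback sets out from 14 and 8 and returns at 22. It closes the ring with a much stronger carbon nucleophile before the butyryl group is present.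
- The lithium enolate of 14 is acylated with 1-acetylimidazole to methyl (2R)-2-methyl-2-(3-methylbut-2-en-1-yl)-3,5-dioxohexanoate F1.
- The sodium enolate of F1 is benzylated with 8 to the 4-arylmethyl diketo ester F2.
- LiN(i-Pr)2 (3.3 equiv, one consumed by the hexanoyl group) generates the terminal carbanion of the β-diketone dianion. This closes the same C6–C1 bond to give the butyryl-free ring-B trione F3.
- Direct C-butyrylation of the only free ring carbon with butyric acid, DCC and DMAP then gives 22.

Step 12. The MOM ethers may be partly lost during ketal hydrolysis. A freed phenol could then add to the neighbouring diketone and dehydrate to a 4H-chromene. The fallback sets out from 19 (with 8) and returns at 22. It unmasks and cyclises before ring A is attached, so no MOM ether is exposed to the acid.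
- 1 M HCl in THF converts 19 into methyl (2R)-2-methyl-2-(3-methylbut-2-en-1-yl)-3,5,7-trioxodecanoate F4.
- KOt-Bu in THF closes the same ring bond to (4R)-2-butanoyl-3,5-dihydroxy-4-methyl-4-(3-methylbut-2-en-1-yl)cyclohexa-2,5-dien-1-one F5.
- The dianion of F5 (NaH, 2 equiv, THF–DMF) is C-benzylated with 8 at the one ring carbon that still bears hydrogen, giving 22.

Step 11. The very electron-rich benzylic bromide may ionise or be attacked by the neighbouring MOM oxygen faster than the diketonate captures it, or the diketonate may be benzylated at oxygen. The fallback sets out from 6 and 19 and returns at 20, and it avoids any benzylic halide.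
- Knoevenagel condensation of aldehyde 6 with 19 (piperidinium acetate, toluene, 4 Å molecular sieves, 60 °C) gives the arylidene diketone F6.
- Its electron-poor alkene is reduced in conjugate fashion with the Hantzsch ester (diethyl 2,6-dimethyl-1,4-dihydropyridine-3,5-dicarboxylate). This leaves the prenyl alkene and all carbonyl groups untouched and gives 20.

Further compounds
F1 | step 13 | methyl (2R)-2-methyl-2-(3-methylbut-2-en-1-yl)-3,5-dioxohexanoate | CC(=O)CC(=O)[C@@](C)(CC=C(C)C)C(=O)OC
F2 | step 13 | methyl (2R)-4-{[3-hexanoyl-6-methoxy-2,4-bis(methoxymethoxy)phenyl]methyl}-2-methyl-2-(3-methylbut-2-en-1-yl)-3,5-dioxohexanoate (C3 enol drawn) | CCCCCC(=O)c1c(OCOC)cc(OC)c(C/C(C(C)=O)=C(/O)[C@@](C)(CC=C(C)C)C(=O)OC)c1OCOC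
F3 | step 13 | (4R)-2-{[3-hexanoyl-6-methoxy-2,4-bis(methoxymethoxy)phenyl]methyl}-3-hydroxy-4-methyl-4-(3-methylbut-2-en-1-yl)cyclohex-2-ene-1,5-dione | CCCCCC(=O)c1c(OCOC)cc(OC)c(CC2=C(O)[C@@](C)(CC=C(C)C)C(=O)CC2=O)c1OCOC
F4 | step 12 | methyl (2R)-2-methyl-2-(3-methylbut-2-en-1-yl)-3,5,7-trioxodecanoate | CCCC(=O)CC(=O)CC(=O)[C@@](C)(CC=C(C)C)C(=O)OC
F5 | step 12 | (4R)-2-butanoyl-3,5-dihydroxy-4-methyl-4-(3-methylbut-2-en-1-yl)cyclohexa-2,5-dien-1-one | O=C1C=C(O)[C@@](C)(CC=C(C)C)C(O)=C1C(=O)CCC
F6 | step 11 | methyl (2R)-4-{[3-hexanoyl-6-methoxy-2,4-bis(methoxymethoxy)phenyl]methylidene}-2-methyl-2-(3-methylbut-2-en-1-yl)-3,5-dioxo-6-(2-propyl-1,3-dioxolan-2-yl)hexanoate | CCCCCC(=O)c1c(OCOC)cc(OC)c(C=C(C(=O)CC2(CCC)OCCO2)C(=O)[C@@](C)(CC=C(C)C)C(=O)OC)c1OCOC
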